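**Assumption:** the target has no stereocentre or stereogenic axis (it is achiral), so "single enantiomer" needs no stereocontrol; the SMILES is taken as the full structure.

## Retrosynthetic overview

1. 7 ⇐ 6: the CH2OH is unveiled last by ester reduction, because a p-hydroxybenzyl alcohol would not survive Br+.
2. 6 ⇐ 5: all three C–Br bonds come from one exhaustive bromination; with both para positions blocked, the three free ortho-to-OH carbons are exactly the three bromination sites.
3. 5 ⇐ 3 + 4: the Ar–CH2 bond is cut between the aryl bromide carbon of 3 and the former aldehyde carbon of 1, two carbons that are both electrophilic; the aldehyde carbon reacts as a carbanion equivalent in the form of its N–H hydrazone 4.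
4. 4 ⇐ 1 + 2, made in the flask.
5. No ring is formed; both benzene rings are bought.

## Route

**Step 1**
Reactants: 1 4-hydroxybenzaldehyde; 2 hydrazine monohydrate; 3 methyl 3-bromo-4-hydroxybenzoate
Product: 5 methyl 4-hydroxy-3-(4-hydroxybenzyl)benzoate, via 4-hydroxybenzaldehyde hydrazone 4 (not isolated)
Conditions: 1 (1.5 equiv), N2H4·H2O (1.5 equiv), THF, rt, 1 h, dried over Na2SO4; then 3 (1.0 equiv), Ni(cod)2 (10 mol %), PMe3 (20 mol %), K3PO4 (4 equiv), THF, 70 °C, 16 h; aq. NH4Cl work-up
Reagents that add atoms: none
Why: Ni(0)-catalysed Wolff–Kishner-type umpolung cross-coupling, in which the aldehyde carbon of 1 (as hydrazone 4) acts as a benzyl carbanion equivalent, is arylated by the oxidative-addition complex of 3 and loses N2 to leave the CH2 bridge; the reaction type is known for aryl bromides, but running both partners as unprotected phenols (as phenoxides, hence the extra base) is untested; no stereocentre is formed.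

**Step 2**
Reactants: 5 methyl 4-hydroxy-3-(4-hydroxybenzyl)benzoate
Product: 6 methyl 3-bromo-5-(3,5-dibromo-4-hydroxybenzyl)-4-hydroxybenzoate
Conditions: Br2 (3.05 equiv), AcOH, 15 °C to rt, dark, 2 h; aq. NaHSO3 quench
Reagents that add atoms: bromine, BrBr
Why: Electrophilic aromatic bromination directed by the two phenolic OH groups; both para positions are blocked, so the only activated sites are the three free ortho carbons and three equivalents of Br2 give the 3,3',5'-tribromide; no stereocentre is formed.

**Step 3**
Reactants: 6 methyl 3-bromo-5-(3,5-dibromo-4-hydroxybenzyl)-4-hydroxybenzoate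
Product: 7 thelephenol, 2-bromo-6-(3,5-dibromo-4-hydroxybenzyl)-4-(hydroxymethyl)phenol
Conditions: DIBAL-H (6 equiv), THF, −78 °C to 0 °C; aq. Rochelle salt, then pH 5–6
Reagents that add atoms: none
Why: DIBAL-H reduction of the methyl ester (the phenols are carried as aluminium phenoxides) gives the primary benzylic alcohol, and aryl C–Br bonds are inert to DIBAL-H at 0 °C or below; no stereocentre is involved.

## Compound list

1 | 4-hydroxybenzaldehyde | O=Cc1ccc(O)cc1 | starting material
2 | hydrazine monohydrate | NN.O | starting material
3 | methyl 3-bromo-4-hydroxybenzoate | COC(=O)c1ccc(O)c(Br)c1 | starting material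
4 | 4-hydroxybenzaldehyde hydrazone, (E)-4-(hydrazinylidenemethyl)phenol | N/N=C/c1ccc(O)cc1 | intermediate
5 | methyl 4-hydroxy-3-(4-hydroxybenzyl)benzoate | COC(=O)c1ccc(O)c(Cc2ccc(O)cc2)c1 | intermediate
6 | methyl 3-bromo-5-(3,5-dibromo-4-hydroxybenzyl)-4-hydroxybenzoate | COC(=O)c1cc(Br)c(O)c(Cc2cc(Br)c(O)c(Br)c2)c1 | intermediate
7 | thelephenol, 2-bromo-6-(3,5-dibromo-4-hydroxybenzyl)-4-(hydroxymethyl)phenol | OCc1cc(Br)c(O)c(Cc2cc(Br)c(O)c(Br)c2)c1 | target

## Step count and risk

Total step count: 3. Longest linear sequence: 3.

**Step 1 (most likely to fail).** The phenoxide of 3 is a slow, chelating oxidative-addition partner. The hydrazone can also act as a reductant and hydrodebrominate 3, or condense to the azine. The electron-rich hydrazone of 1 is a reluctant carbanion equivalent.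
Fallback, setting out from 3 and returning at 5: 3 is O-benzylated (BnBr, K2CO3, DMF) to methyl 4-(benzyloxy)-3-bromobenzoate F1. F1 and commercial 4-(benzyloxy)benzyl chloride are then joined by a nickel-catalysed reductive cross-electrophile coupling (NiBr2·glyme, 4,4'-di-tert-butyl-2,2'-bipyridine, cobalt phthalocyanine co-catalyst, Zn, DMA, 40–60 °C). Here the benzylic chloride carbon is turned into the nucleophilic partner in situ, giving methyl 4-(benzyloxy)-3-[4-(benzyloxy)benzyl]benzoate F2. Hydrogenolysis of both benzyl ethers (H2, Pd/C, EtOAc–MeOH) is safe because no halogen is present yet and gives 5.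

**Step 2.** The ester-bearing ring brominates more slowly than the other ring. If excess Br2 is needed to finish it, ipso attack at the bridge carbon para to OH (dienone formation or cleavage of the diarylmethane) may compete.
Fallback, setting out from 5 and returning at 7: the order of the last two operations is reversed. 5 is reduced (DIBAL-H, THF, −78 to 0 °C) to 2-(4-hydroxybenzyl)-4-(hydroxymethyl)phenol F3, in which both rings are now equally activated. F3 is then tribrominated with exactly 3.0 equiv of NBS in MeCN at −20 °C, giving 7 directly. The low temperature and exact stoichiometry are needed to keep Br+ away from the carbon bearing CH2OH.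

**Step 3.** The ester is deactivated by the para aluminium phenoxide. Forcing it risks over-reduction of the p-hydroxybenzyl alcohol to the methyl compound through a quinone methide, and possibly C–Br reduction.
Fallback, setting out from 6 and returning at 7: 6 is saponified (aq. NaOH, MeOH, 60 °C, then acidified) to 3-bromo-5-(3,5-dibromo-4-hydroxybenzyl)-4-hydroxybenzoic acid F4. The free acid is then reduced with an electrophilic hydride (BH3·SMe2, B(OMe)3, THF, 0 °C to rt), which is selective for CO2H and leaves aryl bromides untouched, giving 7.

## Further compounds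

F1 | step 1 | methyl 4-(benzyloxy)-3-bromobenzoate | COC(=O)c1ccc(OCc2ccccc2)c(Br)c1
F2 | step 1 | methyl 4-(benzyloxy)-3-[4-(benzyloxy)benzyl]benzoate | COC(=O)c1ccc(OCc2ccccc2)c(Cc2ccc(OCc3ccccc3)cc2)c1
F3 | step 2 | 2-(4-hydroxybenzyl)-4-(hydroxymethyl)phenol | OCc1ccc(O)c(Cc2ccc(O)cc2)c1
F4 | step 3 | 3-bromo-5-(3,5-dibromo-4-hydroxybenzyl)-4-hydroxybenzoic acid | OC(=O)c1cc(Br)c(O)c(Cc2cc(Br)c(O)c(Br)c2)c1
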